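## Structural features

Pentaalbaspidin BBBBB is a chain of five six-membered carbocycles, A–B–C–D–E, joined by four methylene bridges. Rings A and E are enolised 2-butanoyl-6,6-dimethylcyclohexane-1,3,5-triones and rings B, C and D are butanoylphloroglucinols; each bridge links a ring carbon lying between two oxygen-bearing carbons to the same kind of carbon in the next ring. There is no stereocentre, so no adjacent stereocentres arise; the only isomerism is keto–enol tautomerism in rings A and E, and the constitution is symmetric about ring C. The fragile elements are the aryl–CH2–aryl links, which acid or base can reopen through quinone-methide-type species with scrambling of the rings, and the free polyphenols and vinylogous acids, which are sensitive to air and base. The real difficulty is constitutional: five alike, highly nucleophilic rings must be connected in a fixed order without statistical methylene condensation, and rings B, C and D are hexasubstituted. The key step exploits ring C, which has oxygen on C2, C4 and C6, the butanoyl carbon on C1 between two of them, and the bridging methylenes on C3 and C5. This pattern arises when the four-carbon chain of a 2,4-disubstituted acetoacetate (oxygen on its C1 and C3, one arm on its C2 and one on its C4) is closed with the two alkyne carbons of a 1-alkoxy ynone, which bring the third oxygen and the acyl group.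

## Logic of the disconnections

26 is cut at the two bonds between the outer methylene carbons and the single unsubstituted carbons of rings B and D, giving 20 and two molecules of 24, which act through 25. Rings A and E are identical, and 20 has exactly one free nuclear carbon on each outer ring and none on ring C, so the two-directional capping has no wrong site available. The forward step needs two conjugate additions of a phenolic carbon to 25 without redistribution of the bridges already present.

24 is traced back through its C–CH2N bond to 23, through the two C–CH3 bonds on one ring carbon to 22, and through the aryl–acyl bond to 21. Each cut removes one substituent from a symmetrical ring. The forward demands are geminal rather than distributed C-methylation, and aminomethylation without dimerisation.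

20 is derived from 19 by cutting eight O–benzyl bonds and one O–ethyl bond. This exchanges a polyphenol that cannot be carried through many steps for a lipophilic ether that can be chromatographed. The forward step must remove benzyl groups without letting benzyl cations alkylate the rings, and must also cleave an aryl ethyl ether, which is feasible because that ether lies ortho to a ketone.

19 is cut at the two aryl–acyl bonds of rings B and D, leading through 18 to 17. Leaving these ketones off the arms keeps the arm unit symmetrical and free of enolisable ketone during the enolate and silylation chemistry. The forward step needs one acylation per outer ring and must tolerate the two phenols of ring C, which are expected to be esterified transiently.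

17 is cut at two bonds of ring C: the bond between the ethoxy-bearing carbon and its arm-bearing neighbour, and the bond between the butanoyl-bearing carbon and the hydroxyl-bearing carbon that was the ester carbon. This leads through 16 and 15 to 10 and 14. A hexasubstituted arene is replaced by two acyclic pieces, the butanoyl group arrives in place, and polarity sets the regiochemistry. The forward step needs the donor-substituted alkyne of 14 to accept a silyl dienolate below the temperature at which 14 fragments.

10 is cut at its two O–Si bonds, giving 9 and then 8. The forward steps are enol silylation, then deprotonation at the γ-carbon and O-silylation of the dienolate.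

8 is cut at the bond between its α-carbon and the benzylic methylene, giving 7 and 5. 7 is cut at the bond between its γ-carbon and the benzylic methylene, giving 6 and 5. Both arms therefore come from one electrophile, and the demand is carbon-selective alkylation first at the γ- and then at the α-carbon.

5 is traced through 4 to 3 by exchanging the C–Cl bond for a C–O bond, 3 to 2 by reduction, and 2 to 1 by cutting three O–benzyl bonds. Because 5 ionises very easily, the forward step must make it without acid and keep it as a cold solution that serves both alkylations. The benzylation must go to oxygen rather than to the ring carbons.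

14 is traced to 13 by oxidation, and 13 is cut at the bond between the alkyne carbon and the carbinol carbon, giving 11 and 12. The forward steps must stay non-acidic so that the alkoxyalkyne survives.

## Other disconnections considered

Alternative 1: The two bonds between C3 and C5 of ring C and the inner methylene carbons are cut. In the forward sense two equivalents of the benzylic zinc chloride A2 would couple with the diiodide A3 under Pd(OAc)2 and SPhos to give the nona-O-benzyl trimer A1, with no ring closed.
- In favour: all three rings come from one benzylated butanoylphloroglucinol family and each brings its own butanoyl group. A1 carries nine identical benzyl ethers, so a single hydrogenolysis would give 20 with no ethyl ether to cleave and no late acylation. On this end-game the alternative is better than the chosen plan. Coupling of a benzylic zinc reagent with an aryl iodide is an established reaction class, whereas the chosen key step uses an untried dienophile, so on precedent it is also better. Its step count should be equal or lower.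
- Against: each C–I bond of A3 lies between two benzyloxy groups and the zinc-bearing carbon of A2 between two more, so a tetra-ortho-substituted diarylmethane must form twice on an electron-rich iodide. Mono-coupling with protodeiodination and homocoupling of A2 are the foreseeable losses. Forming A2 also requires zinc insertion at a benzylic position that ionises readily.
- Comparison: both plans arrive at the same hexasubstituted ring C. The alternative keeps the ring aromatic throughout and is limited by sterics at the metal. The chosen plan builds the ring and is limited by the electronics of the alkyne, but its bond formation is not hindered by ortho substituents around a metal centre.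

Alternative 2: Four ring bonds are cut so that rings B and D are grown on a preformed ring C. Each diene unit of the tetrakis(silyloxy) bis-diene A5 would join 14 through its arm-bearing terminus (to the ethoxy-bearing alkyne carbon) and its ketene-acetal carbon (to the acyl-bearing alkyne carbon), and aromatisation would give A4 with both outer rings closed.
- In favour: the diene carbons next to the ester are unsubstituted, which is the less hindered and better-known pattern, so on diene reactivity the alternative is better. The butanoyl groups of rings B and D arrive with 14, and the free nuclear carbon needed for capping appears on each outer ring automatically.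
- Against: two annulations must both succeed in one flask. The unsubstituted carbon next to the ester opens the competing three-carbon closure onto the ketone, which the arm blocks in the chosen plan. Two ethyl ethers must be cleaved instead of one. Ring C of A4 still lacks its butanoyl group at a carbon between two benzyloxy groups, while rings B and D each offer a far more nucleophilic carbon between two free hydroxyls, so a late acylation would go to the wrong rings.
- Comparison: the reaction type and the uncertainty about the alkoxy ynone are the same, but doubled. The step count to A4 is comparable, but the ring C acylation problem adds steps, so the chosen plan is better on the end-game.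

Alternative 3: Ring C is cut at the two bonds that insert two alkyne carbons between the carbonyl carbon and the arm-bearing carbon of a cyclobutenone. Heating the cyclobutenone A7 with the siloxyalkyne A8 in toluene would set off a pericyclic cascade (four-electron ring opening, (2+2) uptake of the alkyne, a second ring opening and six-electron ring closure) ending in the bis(triisopropylsilyl) ether A6.
- In favour: this cascade is well established for siloxyalkynes and its regiochemistry follows from the mechanism, so on precedent and regiocontrol it is better than the chosen plan. A6 carries silyl ethers and one free phenol and no alkyl ether, which is also better for deprotection. The conditions are neutral.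
- Against: A6 has no butanoyl group on ring C. That ketone would have to be introduced later at a carbon between a hydroxyl and a bulky silyloxy group, together with the acylation of rings B and D. A7 and A8 each need several steps from 3, so the sequence is longer.
- Comparison: both plans build ring C from acyclic or small-ring pieces with both arms in place. The chosen plan delivers the acyl group during ring formation from inexpensive acetoacetate; the alternative is mechanistically safer but less step-economic.

Key step: step 10

Remark: the configuration at the sp3 centres of 8, 13 and 15 and the double-bond geometry of 9 and 10 are uncontrolled and immaterial, since all are erased before the achiral arene 17. Compound 5 is handled only as a cold THF solution and is never concentrated.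

## Route

Step 1
Reactants: 1 2,4,6-trihydroxybenzaldehyde
Product: 2 2,4,6-tris(benzyloxy)benzaldehyde
Conditions: BnBr (excess), K2CO3, DMF, 60 °C
Reagents that add atoms: benzyl bromide, BrCc1ccccc1
Why: Williamson etherification; carbonate in a dipolar aprotic solvent favours O- over C-benzylation, the formyl group lowers the carbon nucleophilicity of the ring, and excess reagent with warming overcomes the two chelated ortho hydroxyls.

Step 2
Reactants: 2 2,4,6-tris(benzyloxy)benzaldehyde
Product: 3 [2,4,6-tris(benzyloxy)phenyl]methanol
Conditions: NaBH4, THF/MeOH, 0 °C; neutral aqueous work-up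
Reagents that add atoms: none
Why: Borohydride reduction of an aryl aldehyde leaves benzyl ethers untouched; the work-up is kept non-acidic because the product is a readily ionised benzylic alcohol.

Step 3
Reactants: 3 [2,4,6-tris(benzyloxy)phenyl]methanol
Product: 5 1,3,5-tris(benzyloxy)-2-(chloromethyl)benzene, via benzylic mesylate 4 (not isolated)
Conditions: n-BuLi (1.0 equiv), THF, −78 °C; MsCl (1.0 equiv), −78 to −20 °C; kept as a THF solution at −78 °C under argon
Reagents that add atoms: methanesulfonyl chloride, CS(=O)(=O)Cl
Why: Sulfonylation of the lithium alkoxide gives mesylate 4, which is displaced at once by the lithium chloride formed in the same flask (an alcohol-to-chloride exchange that generates no acid). The chloride is drawn from this cold stock solution for steps 4 and 5, because warming or concentration would let it alkylate its own electron-rich ring.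

Step 4
Reactants: 6 methyl acetoacetate, 5 1,3,5-tris(benzyloxy)-2-(chloromethyl)benzene
Product: 7 methyl 3-oxo-5-[2,4,6-tris(benzyloxy)phenyl]pentanoate
Conditions: 6 (excess), NaH, then n-BuLi, THF, 0 °C; solution of 5 added at −78 °C, then 0 °C; aq. NH4Cl
Reagents that add atoms: none
Why: γ-Alkylation of the acetoacetate dianion, which reacts at its more basic terminal carbon; excess dianion and cold addition ensure the electrophile is consumed before it can self-condense.

Step 5
Reactants: 7 methyl 3-oxo-5-[2,4,6-tris(benzyloxy)phenyl]pentanoate, 5 1,3,5-tris(benzyloxy)-2-(chloromethyl)benzene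
Product: 8 methyl 3-oxo-5-[2,4,6-tris(benzyloxy)phenyl]-2-{[2,4,6-tris(benzyloxy)phenyl]methyl}pentanoate
Conditions: NaH (1.0 equiv), THF, 0 °C; solution of 5 added at −78 °C, then rt
Reagents that add atoms: none
Why: C-Alkylation of a β-keto ester sodium enolate at the doubly activated carbon; the tight ion pair in THF favours carbon over oxygen, and the 2,6-disubstituted benzyl group makes a second alkylation at the same carbon unlikely. The new centre is racemic and is lost in step 6.

Step 6
Reactants: 8 methyl 3-oxo-5-[2,4,6-tris(benzyloxy)phenyl]-2-{[2,4,6-tris(benzyloxy)phenyl]methyl}pentanoate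
Product: 9 methyl 5-[2,4,6-tris(benzyloxy)phenyl]-2-{[2,4,6-tris(benzyloxy)phenyl]methyl}-3-[(trimethylsilyl)oxy]pent-2-enoate
Conditions: Me3SiCl, Et3N, toluene, rt; filtration and concentration under argon
Reagents that add atoms: chlorotrimethylsilane, C[Si](C)(C)Cl
Why: O-Silylation of the enolisable β-keto ester gives the 3-silyloxy enoate, the usual first stage in preparing 1,3-bis(silyloxy)dienes.

Step 7
Reactants: 9 methyl 5-[2,4,6-tris(benzyloxy)phenyl]-2-{[2,4,6-tris(benzyloxy)phenyl]methyl}-3-[(trimethylsilyl)oxy]pent-2-enoate
Product: 10 1-methoxy-5-[2,4,6-tris(benzyloxy)phenyl]-2-{[2,4,6-tris(benzyloxy)phenyl]methyl}-1,3-bis[(trimethylsilyl)oxy]penta-1,3-diene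
Conditions: LiN(i-Pr)2, THF, −78 °C; Me3SiCl, −78 to 0 °C; non-aqueous work-up (pentane, filtration), used crude
Reagents that add atoms: chlorotrimethylsilane, C[Si](C)(C)Cl
Why: Deprotonation at the γ-carbon gives the extended ester dienolate, which the hard silicon electrophile traps on oxygen as the silyl ketene acetal; the moisture-sensitive diene is not purified.

Step 8
Reactants: 11 ethoxyethyne, 12 butanal
Product: 13 1-ethoxyhex-1-yn-3-ol
Conditions: 11, n-BuLi, THF, −78 °C; then 12, −78 to −20 °C; water quench
Reagents that add atoms: none
Why: 1,2-Addition of lithium ethoxyacetylide to an aldehyde; the neutral quench avoids Meyer–Schuster rearrangement of the ethoxyethynyl carbinol, and the racemic centre is removed in step 9.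

Step 9
Reactants: 13 1-ethoxyhex-1-yn-3-ol
Product: 14 1-ethoxyhex-1-yn-3-one
Conditions: activated MnO2, CH2Cl2, rt
Reagents that add atoms: none
Why: Heterogeneous, acid-free oxidation of a propargylic alcohol, the classical access to 1-alkoxy ynones, which spares the ynol ether.

Step 10
Reactants: 10 1-methoxy-5-[2,4,6-tris(benzyloxy)phenyl]-2-{[2,4,6-tris(benzyloxy)phenyl]methyl}-1,3-bis[(trimethylsilyl)oxy]penta-1,3-diene, 14 1-ethoxyhex-1-yn-3-one
Product: 17 1-[2-ethoxy-4,6-dihydroxy-3,5-bis({[2,4,6-tris(benzyloxy)phenyl]methyl})phenyl]butan-1-one, via cyclohexadiene cycloadduct 15 (not isolated), via aryl trimethylsilyl ether 16 (not isolated)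
Conditions: toluene, 20 to 60 °C, argon; then 10% aq. citric acid, THF, 0 °C
Reagents that add atoms: none
Why: Proposed new method: the step is planned as a stepwise polar (4+2) cycloaddition in which the arm-bearing terminal carbon of silyl dienolate 10 attacks the ethoxy-bearing alkyne carbon of 14 in a Mukaiyama–Michael sense, leaving an allenyl enolate and a cation at the former ketene-acetal carbon that its two oxygens stabilise. The enolate carbon next to the butanoyl group then bonds to that cationic carbon in a six-membered closure that is exo with respect to the oxocarbenium C=O bond and has the enolate double bond outside the new ring, giving cyclohexa-1,4-diene 15, so ring C closes in the second bond-forming event. Loss of methoxytrimethylsilane and shift of the ring hydrogen aromatise 15 to aryl silyl ether 16, and dilute acid frees the second phenol to give 17. The closest known reaction type is the thermal cycloaddition–aromatisation of 1-alkoxy-1,3-bis(silyloxy)-1,3-dienes with acetylenic ketones and esters to resorcinols; a 1-alkoxy ynone has not been used as the two-carbon partner, but such ynones accept heteroatom nucleophiles at the alkoxy-bearing carbon. No stereocentre remains, since the two sp3 centres of 15 are erased on aromatisation. The selectivity required is regiochemical and is secured by polarity: the most nucleophilic diene carbon pairs with the β-carbon of the ynone, and the rival three-carbon closure through the carbon next to the ester is blocked because that carbon carries an arm and the ring so formed could not aromatise. The temperature is kept at or below 60 °C because ethyl ynol ethers lose ethene to give ketenes when heated further.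

Step 11
Reactants: 17 1-[2-ethoxy-4,6-dihydroxy-3,5-bis({[2,4,6-tris(benzyloxy)phenyl]methyl})phenyl]butan-1-one
Product: 19 1-[2-ethoxy-4,6-dihydroxy-3,5-bis({[2,4,6-tris(benzyloxy)-3-butanoylphenyl]methyl})phenyl]butan-1-one, via ring C bis(butanoate) 18 (not isolated)
Conditions: butanoic acid, (CF3CO)2O, CH2Cl2, 0 °C to rt; volatiles removed; then K2CO3 (cat.), MeOH/THF, rt
Reagents that add atoms: butanoic acid, CCCC(=O)O
Why: Friedel–Crafts acylation by the mixed anhydride at one of the two equivalent free carbons of each trialkoxy ring, the first ketone deactivating its ring against a second. Ring C is fully substituted, so only its phenols are esterified, and carbonate methanolysis removes these aryl esters and converges any partly O-acylated material on 19.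

Step 12
Reactants: 19 1-[2-ethoxy-4,6-dihydroxy-3,5-bis({[2,4,6-tris(benzyloxy)-3-butanoylphenyl]methyl})phenyl]butan-1-one
Product: 20 1-{3,5-bis[(3-butanoyl-2,4,6-trihydroxyphenyl)methyl]-2,4,6-trihydroxyphenyl}butan-1-one
Conditions: BCl3 (excess), pentamethylbenzene, CH2Cl2, −78 °C to rt; MeOH then water
Reagents that add atoms: none
Why: Lewis-acid ether cleavage in which pentamethylbenzene traps the benzyl cations before they can C-benzylate the phloroglucinol rings. The ethyl ether lies ortho to the ring C ketone, so boron chelation delivers chloride to the ethyl carbon (chelation-assisted dealkylation) while the ketones survive.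

Step 13
Reactants: 21 phloroglucinol
Product: 22 1-(2,4,6-trihydroxyphenyl)butan-1-one
Conditions: butanoyl chloride, AlCl3, PhNO2/CH2Cl2, 0 °C to rt; aq. HCl
Reagents that add atoms: butanoyl chloride, CCCC(=O)Cl
Why: Friedel–Crafts C-acylation of phloroglucinol, which stops at the mono-ketone because the acyl group deactivates the ring.

Step 14
Reactants: 22 1-(2,4,6-trihydroxyphenyl)butan-1-one
Product: 23 2-butanoyl-3,5-dihydroxy-6,6-dimethylcyclohexa-2,4-dien-1-one
Conditions: NaOMe (3 equiv), MeI (2 equiv), MeOH, 0 °C to rt; aq. HCl
Reagents that add atoms: iodomethane, CI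
Why: Dearomatising geminal C-methylation of the acylphloroglucinol polyanion; the second methyl enters the carbon already methylated to give the cross-conjugated trione, whose stabilised anion is a poorer nucleophile, and limiting the iodide curbs methylation of the remaining CH.

Step 15
Reactants: 23 2-butanoyl-3,5-dihydroxy-6,6-dimethylcyclohexa-2,4-dien-1-one
Product: 24 2-butanoyl-4-[(dimethylamino)methyl]-3,5-dihydroxy-6,6-dimethylcyclohexa-2,4-dien-1-one
Conditions: N,N-dimethylmethyleneiminium iodide, Et3N, CH2Cl2, 0 °C to rt
Reagents that add atoms: N,N-dimethylmethyleneiminium iodide, C[N+](C)=C.[I-]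
Why: Mannich aminomethylation at the only remaining nucleophilic ring carbon of the enolised trione; the preformed iminium salt in slight excess suppresses the methylene-bridged dimer.

Step 16
Reactants: 20 1-{3,5-bis[(3-butanoyl-2,4,6-trihydroxyphenyl)methyl]-2,4,6-trihydroxyphenyl}butan-1-one, 24 2-butanoyl-4-[(dimethylamino)methyl]-3,5-dihydroxy-6,6-dimethylcyclohexa-2,4-dien-1-one (two molecules, one for each outer ring; 2.2–2.5 equiv used)
Product: 26 pentaalbaspidin BBBBB, via methylidene trione 25 (not isolated)
Conditions: 1,4-dioxane, 80 °C, argon
Reagents that add atoms: second molecule of Mannich base 24, CCCC(=O)C1=C(O)C(CN(C)C)=C(O)C(C)(C)C1=O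
Why: Thermal loss of dimethylamine from the zwitterionic Mannich base gives alkylidene trione 25, a quinone-methide equivalent, which takes up the one free nuclear carbon of ring B and of ring D in a conjugate (Friedel–Crafts-type) addition. Ring C has no free carbon, so the two-directional capping is site-specific and consumes two molecules of 24 per molecule of 20.

## Compound list

1 | 2,4,6-trihydroxybenzaldehyde | O=Cc1c(O)cc(O)cc1O | starting material
2 | 2,4,6-tris(benzyloxy)benzaldehyde | O=Cc1c(OCc2ccccc2)cc(OCc2ccccc2)cc1OCc1ccccc1 | intermediate
3 | [2,4,6-tris(benzyloxy)phenyl]methanol | OCc1c(OCc2ccccc2)cc(OCc2ccccc2)cc1OCc1ccccc1 | intermediate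
4 | [2,4,6-tris(benzyloxy)phenyl]methyl methanesulfonate | CS(=O)(=O)OCc1c(OCc2ccccc2)cc(OCc2ccccc2)cc1OCc1ccccc1 | intermediate
5 | 1,3,5-tris(benzyloxy)-2-(chloromethyl)benzene | ClCc1c(OCc2ccccc2)cc(OCc2ccccc2)cc1OCc1ccccc1 | intermediate
6 | methyl acetoacetate | COC(=O)CC(C)=O | starting material
7 | methyl 3-oxo-5-[2,4,6-tris(benzyloxy)phenyl]pentanoate | COC(=O)CC(=O)CCc1c(OCc2ccccc2)cc(OCc2ccccc2)cc1OCc1ccccc1 | intermediate
8 | methyl 3-oxo-5-[2,4,6-tris(benzyloxy)phenyl]-2-{[2,4,6-tris(benzyloxy)phenyl]methyl}pentanoate (racemic) | COC(=O)C(Cc1c(OCc2ccccc2)cc(OCc2ccccc2)cc1OCc1ccccc1)C(=O)CCc1c(OCc2ccccc2)cc(OCc2ccccc2)cc1OCc1ccccc1 | intermediate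
9 | methyl 5-[2,4,6-tris(benzyloxy)phenyl]-2-{[2,4,6-tris(benzyloxy)phenyl]methyl}-3-[(trimethylsilyl)oxy]pent-2-enoate (mixture of double-bond isomers) | COC(=O)C(Cc1c(OCc2ccccc2)cc(OCc2ccccc2)cc1OCc1ccccc1)=C(O[Si](C)(C)C)CCc1c(OCc2ccccc2)cc(OCc2ccccc2)cc1OCc1ccccc1 | intermediate
10 | 1-methoxy-5-[2,4,6-tris(benzyloxy)phenyl]-2-{[2,4,6-tris(benzyloxy)phenyl]methyl}-1,3-bis[(trimethylsilyl)oxy]penta-1,3-diene (drawn 1Z,3Z; geometry without consequence) | CO/C(O[Si](C)(C)C)=C(Cc1c(OCc2ccccc2)cc(OCc2ccccc2)cc1OCc1ccccc1)/C(O[Si](C)(C)C)=C/Cc1c(OCc2ccccc2)cc(OCc2ccccc2)cc1OCc1ccccc1 | intermediate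
11 | ethoxyethyne | C#COCC | starting material
12 | butanal | CCCC=O | starting material
13 | 1-ethoxyhex-1-yn-3-ol (racemic) | CCCC(O)C#COCC | intermediate
14 | 1-ethoxyhex-1-yn-3-one | CCCC(=O)C#COCC | intermediate
15 | 1-[2-ethoxy-6-methoxy-3,5-bis({[2,4,6-tris(benzyloxy)phenyl]methyl})-4,6-bis[(trimethylsilyl)oxy]cyclohexa-1,4-dien-1-yl]butan-1-one (diastereomer mixture) | CCCC(=O)C1=C(OCC)C(Cc2c(OCc3ccccc3)cc(OCc3ccccc3)cc2OCc2ccccc2)C(O[Si](C)(C)C)=C(Cc2c(OCc3ccccc3)cc(OCc3ccccc3)cc2OCc2ccccc2)C1(OC)O[Si](C)(C)C | intermediate
16 | 1-[2-ethoxy-6-hydroxy-3,5-bis({[2,4,6-tris(benzyloxy)phenyl]methyl})-4-[(trimethylsilyl)oxy]phenyl]butan-1-one | CCCC(=O)c1c(O)c(Cc2c(OCc3ccccc3)cc(OCc3ccccc3)cc2OCc2ccccc2)c(O[Si](C)(C)C)c(Cc2c(OCc3ccccc3)cc(OCc3ccccc3)cc2OCc2ccccc2)c1OCC | intermediate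
17 | 1-[2-ethoxy-4,6-dihydroxy-3,5-bis({[2,4,6-tris(benzyloxy)phenyl]methyl})phenyl]butan-1-one | CCCC(=O)c1c(O)c(Cc2c(OCc3ccccc3)cc(OCc3ccccc3)cc2OCc2ccccc2)c(O)c(Cc2c(OCc3ccccc3)cc(OCc3ccccc3)cc2OCc2ccccc2)c1OCC | intermediate
18 | 2-butanoyl-3-ethoxy-4,6-bis({[2,4,6-tris(benzyloxy)-3-butanoylphenyl]methyl})-1,5-phenylene dibutanoate | CCCC(=O)Oc1c(C(=O)CCC)c(OCC)c(Cc2c(OCc3ccccc3)cc(OCc3ccccc3)c(C(=O)CCC)c2OCc2ccccc2)c(OC(=O)CCC)c1Cc1c(OCc2ccccc2)cc(OCc2ccccc2)c(C(=O)CCC)c1OCc1ccccc1 | intermediate
19 | 1-[2-ethoxy-4,6-dihydroxy-3,5-bis({[2,4,6-tris(benzyloxy)-3-butanoylphenyl]methyl})phenyl]butan-1-one | CCCC(=O)c1c(O)c(Cc2c(OCc3ccccc3)cc(OCc3ccccc3)c(C(=O)CCC)c2OCc2ccccc2)c(O)c(Cc2c(OCc3ccccc3)cc(OCc3ccccc3)c(C(=O)CCC)c2OCc2ccccc2)c1OCC | intermediate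
20 | 1-{3,5-bis[(3-butanoyl-2,4,6-trihydroxyphenyl)methyl]-2,4,6-trihydroxyphenyl}butan-1-one | CCCC(=O)c1c(O)c(Cc2c(O)cc(O)c(C(=O)CCC)c2O)c(O)c(Cc2c(O)cc(O)c(C(=O)CCC)c2O)c1O | intermediate
21 | phloroglucinol (benzene-1,3,5-triol) | Oc1cc(O)cc(O)c1 | starting material
22 | 1-(2,4,6-trihydroxyphenyl)butan-1-one | CCCC(=O)c1c(O)cc(O)cc1O | intermediate
23 | 2-butanoyl-3,5-dihydroxy-6,6-dimethylcyclohexa-2,4-dien-1-one | CCCC(=O)C1=C(O)C=C(O)C(C)(C)C1=O | intermediate
24 | 2-butanoyl-4-[(dimethylamino)methyl]-3,5-dihydroxy-6,6-dimethylcyclohexa-2,4-dien-1-one | CCCC(=O)C1=C(O)C(CN(C)C)=C(O)C(C)(C)C1=O | intermediate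
25 | 2-butanoyl-3-hydroxy-6,6-dimethyl-4-methylidenecyclohex-2-ene-1,5-dione | CCCC(=O)C1=C(O)C(=C)C(=O)C(C)(C)C1=O | intermediate
26 | pentaalbaspidin BBBBB | CCCC(=O)C1=C(O)C(Cc2c(O)c(Cc3c(O)c(Cc4c(O)c(CC5=C(O)C(C)(C)C(=O)C(C(=O)CCC)=C5O)c(O)c(C(=O)CCC)c4O)c(O)c(C(=O)CCC)c3O)c(O)c(C(=O)CCC)c2O)=C(O)C(C)(C)C1=O | target

## Step count and least certain steps

Total: 16 steps. Longest linear sequence: 11 steps (steps 1, 2, 3, 4, 5, 6, 7, 10, 11, 12, 16).

Step 10 (key step). The most likely failure is that conjugate addition to the donor-deactivated alkyne is slower than hydrolytic or thermal decay of the diene, or that the ynol ether loses ethene on heating before it is attacked. A catalytic amount of Me3SiOSO2CF3 at low temperature would be the first change of conditions. The fallback uses known Mannich-base chemistry and sets out from 22: double aminomethylation with N,N-dimethylmethyleneiminium iodide should give 1-{3,5-bis[(dimethylamino)methyl]-2,4,6-trihydroxyphenyl}butan-1-one F1. Heating F1 in dioxane with a large excess of 22 should give 20 by two quinone-methide alkylations, the excess suppressing higher oligomers. This path comes back to the route at 20 and bypasses 17 to 19.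

Step 4. The ionising benzylic electrophile may alkylate the ring of a second molecule of itself before it meets the dianion, or react at enolate oxygen, because its cation is exceptionally stabilised; its stock solution may also lose titre before use. The fallback avoids any benzylic halide and sets out from 2: Claisen–Schmidt condensation with excess acetone (aq. NaOH) should give (E)-4-[2,4,6-tris(benzyloxy)phenyl]but-3-en-2-one F2. Conjugate reduction with catalytic [(Ph3P)CuH]6 and a silane, which leaves benzyl ethers alone, should give 4-[2,4,6-tris(benzyloxy)phenyl]butan-2-one F3. Carboxylation of F3 at the methyl group with NaH and dimethyl carbonate comes back to the route at 7.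

Step 5. The same electrophile may give an enol ether by O-alkylation, since a cation-like benzyl group is a hard electrophile, and the stock solution of 5 will have aged while 7 was being isolated. The fallback sets out from 7 and 2: Knoevenagel condensation (piperidine, acetic acid, toluene, removal of water) should give methyl 3-oxo-5-[2,4,6-tris(benzyloxy)phenyl]-2-{[2,4,6-tris(benzyloxy)phenyl]methylidene}pentanoate F4. Conjugate reduction of F4 with diethyl 2,6-dimethyl-1,4-dihydropyridine-3,5-dicarboxylate comes back to the route at 8. Taken together with the fallback for step 4, this removes 5 and step 3 from the route altogether.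

Step 11. With the ring C phenols free, the acidic medium may promote ipso protonation of an outer ring with loss or migration of an arm, and O-acylation may use up the mixed anhydride before C-acylation is complete. The fallback sets out from 17: benzylation (BnBr, Cs2CO3, DMF) should give 1-[2,4-bis(benzyloxy)-6-ethoxy-3,5-bis({[2,4,6-tris(benzyloxy)phenyl]methyl})phenyl]butan-1-one F5. With no phenol left, acylation with butanoyl chloride and SnCl4 at −78 °C should give 1-[2,4-bis(benzyloxy)-6-ethoxy-3,5-bis({[2,4,6-tris(benzyloxy)-3-butanoylphenyl]methyl})phenyl]butan-1-one F6. Treatment of F6 with BCl3 and pentamethylbenzene comes back to the route at 20.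

Step 12. Cleavage of the ethyl ether may lag behind debenzylation, or benzyl cations and the Lewis acid may alkylate the rings or scramble the methylene bridges, because the product rings are strongly nucleophilic. The fallback sets out from 19: hydrogenolysis (H2, Pd on carbon, ethyl acetate/methanol) removes the benzyl groups without forming cations and should give 1-{3,5-bis[(3-butanoyl-2,4,6-trihydroxyphenyl)methyl]-2-ethoxy-4,6-dihydroxyphenyl}butan-1-one F7. Chelation-directed cleavage of the ethyl ether of F7 with BBr3 at low temperature comes back to the route at 20.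

Step 16. Retro-Mannich release of 23 would let 25 be captured by 23 instead of 20, leading to a methylene-bridged dimer of the trione; the second capping may also stall, and the liberated amine may promote redistribution of bridges. The fallback reverses the polarity and sets out from 20: aminomethylation of the free carbons of rings B and D with N,N-dimethylmethyleneiminium iodide should give 1-[3,5-bis({3-butanoyl-5-[(dimethylamino)methyl]-2,4,6-trihydroxyphenyl}methyl)-2,4,6-trihydroxyphenyl]butan-1-one F8. Heating F8 with excess 23, the acidic trione now acting as the nucleophile, comes back to the route at 26.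

## Further compounds

F1 | step 10 | 1-{3,5-bis[(dimethylamino)methyl]-2,4,6-trihydroxyphenyl}butan-1-one | CCCC(=O)c1c(O)c(CN(C)C)c(O)c(CN(C)C)c1O
F2 | step 4 | (E)-4-[2,4,6-tris(benzyloxy)phenyl]but-3-en-2-one | CC(=O)/C=C/c1c(OCc2ccccc2)cc(OCc2ccccc2)cc1OCc1ccccc1
F3 | step 4 | 4-[2,4,6-tris(benzyloxy)phenyl]butan-2-one | CC(=O)CCc1c(OCc2ccccc2)cc(OCc2ccccc2)cc1OCc1ccccc1
F4 | step 5 | methyl 3-oxo-5-[2,4,6-tris(benzyloxy)phenyl]-2-{[2,4,6-tris(benzyloxy)phenyl]methylidene}pentanoate (mixture of double-bond isomers) | COC(=O)C(=Cc1c(OCc2ccccc2)cc(OCc2ccccc2)cc1OCc1ccccc1)C(=O)CCc1c(OCc2ccccc2)cc(OCc2ccccc2)cc1OCc1ccccc1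
F5 | step 11 | 1-[2,4-bis(benzyloxy)-6-ethoxy-3,5-bis({[2,4,6-tris(benzyloxy)phenyl]methyl})phenyl]butan-1-one | CCCC(=O)c1c(OCc2ccccc2)c(Cc2c(OCc3ccccc3)cc(OCc3ccccc3)cc2OCc2ccccc2)c(OCc2ccccc2)c(Cc2c(OCc3ccccc3)cc(OCc3ccccc3)cc2OCc2ccccc2)c1OCC
F6 | step 11 | 1-[2,4-bis(benzyloxy)-6-ethoxy-3,5-bis({[2,4,6-tris(benzyloxy)-3-butanoylphenyl]methyl})phenyl]butan-1-one | CCCC(=O)c1c(OCc2ccccc2)c(Cc2c(OCc3ccccc3)cc(OCc3ccccc3)c(C(=O)CCC)c2OCc2ccccc2)c(OCc2ccccc2)c(Cc2c(OCc3ccccc3)cc(OCc3ccccc3)c(C(=O)CCC)c2OCc2ccccc2)c1OCC
F7 | step 12 | 1-{3,5-bis[(3-butanoyl-2,4,6-trihydroxyphenyl)methyl]-2-ethoxy-4,6-dihydroxyphenyl}butan-1-one | CCCC(=O)c1c(O)c(Cc2c(O)cc(O)c(C(=O)CCC)c2O)c(O)c(Cc2c(O)cc(O)c(C(=O)CCC)c2O)c1OCC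
F8 | step 16 | 1-[3,5-bis({3-butanoyl-5-[(dimethylamino)methyl]-2,4,6-trihydroxyphenyl}methyl)-2,4,6-trihydroxyphenyl]butan-1-one | CCCC(=O)c1c(O)c(Cc2c(O)c(CN(C)C)c(O)c(C(=O)CCC)c2O)c(O)c(Cc2c(O)c(CN(C)C)c(O)c(C(=O)CCC)c2O)c1O
A1 | alternative 1 | nona-O-benzyl B–C–D trimer, 1-[2,4,6-tris(benzyloxy)-3,5-bis({[2,4,6-tris(benzyloxy)-3-butanoylphenyl]methyl})phenyl]butan-1-one | CCCC(=O)c1c(OCc2ccccc2)cc(OCc2ccccc2)c(Cc2c(OCc3ccccc3)c(Cc3c(OCc4ccccc4)cc(OCc4ccccc4)c(C(=O)CCC)c3OCc3ccccc3)c(OCc3ccccc3)c(C(=O)CCC)c2OCc2ccccc2)c1OCc1ccccc1
A2 | alternative 1 | {[2,4,6-tris(benzyloxy)-3-butanoylphenyl]methyl}zinc chloride | Cl[Zn]Cc1c(OCc2ccccc2)cc(OCc2ccccc2)c(C(=O)CCC)c1OCc1ccccc1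
A3 | alternative 1 | 1-[2,4,6-tris(benzyloxy)-3,5-diiodophenyl]butan-1-one | CCCC(=O)c1c(OCc2ccccc2)c(I)c(OCc2ccccc2)c(I)c1OCc1ccccc1
A4 | alternative 2 | B–C–D trimer with rings B and D as mono-ethyl ethers and benzyl-protected, unacylated ring C | CCOc1c(Cc2c(OCc3ccccc3)cc(OCc3ccccc3)c(Cc3c(O)cc(O)c(C(=O)CCC)c3OCC)c2OCc2ccccc2)c(O)cc(O)c1C(=O)CCC
A5 | alternative 2 | tetrakis(trimethylsilyl) bis-dienol ether of dimethyl 5,5'-[2,4,6-tris(benzyloxy)-1,3-phenylene]bis(3-oxopentanoate) (double-bond geometry undefined) | COC(O[Si](C)(C)C)=CC(O[Si](C)(C)C)=CCc1c(OCc2ccccc2)cc(OCc2ccccc2)c(CC=C(O[Si](C)(C)C)C=C(OC)O[Si](C)(C)C)c1OCc1ccccc1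
A6 | alternative 3 | 3,5-bis[(triisopropylsilyl)oxy]-2,4-bis({[2,4,6-tris(benzyloxy)phenyl]methyl})phenol | Oc1cc(O[Si](C(C)C)(C(C)C)C(C)C)c(Cc2c(OCc3ccccc3)cc(OCc3ccccc3)cc2OCc2ccccc2)c(O[Si](C(C)C)(C(C)C)C(C)C)c1Cc1c(OCc2ccccc2)cc(OCc2ccccc2)cc1OCc1ccccc1
A7 | alternative 3 | 2-{[2,4,6-tris(benzyloxy)phenyl]methyl}-3-[(triisopropylsilyl)oxy]cyclobut-2-en-1-one | O=C1CC(O[Si](C(C)C)(C(C)C)C(C)C)=C1Cc1c(OCc2ccccc2)cc(OCc2ccccc2)cc1OCc1ccccc1
A8 | alternative 3 | triisopropyl({3-[2,4,6-tris(benzyloxy)phenyl]prop-1-yn-1-yl}oxy)silane | CC(C)[Si](OC#CCc1c(OCc2ccccc2)cc(OCc2ccccc2)cc1OCc1ccccc1)(C(C)C)C(C)C
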